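**Retrosynthetic overview**

- The strategy rests on unit Q (the 7‑hydroxycoumarin‑6‑yl part): in its benzene ring C4a–C5–C6–C7–C8–C8a the ether oxygen on C6 and the lactone oxygen on C8a are para, a hydroquinone monoether. This ring is therefore cut by a Dötz benzannulation into a carbene carbon (C6, carrying the aryloxy group of unit P), a 1‑methoxyvinyl group (C7, C8), one CO (C8a) and 3,3‑diethoxyprop‑1‑yne (C5, C4a and the masked C4).
- The diaryl ether bond to the doubly flanked 5‑OH of unit P (the 6,7‑dioxygenated coumarin) is made by acyloxy‑for‑aryloxy exchange at a chromium carbene carbon, not by arylation.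
- The phenol of unit P, 5‑hydroxy‑6,7‑dimethoxycoumarin, comes from isoscopoletin: the free 6‑OH directs formylation to C5, the 6‑OH is methylated, and Baeyer–Villiger oxidation turns the formyl group into the 5‑OH.
- Ring order: both rings of unit P are bought; the benzene ring of unit Q is closed by the benzannulation; the pyranone ring of unit Q follows by Wittig olefination–lactonisation; BBr3 then frees the three phenols.

Key step: step 6

Remark: the target has no stereocentre; isoscopoletin (6‑hydroxy‑7‑methoxycoumarin) is taken as a purchasable starting material.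

**Route**

Step 1
Reactants: 1 isoscopoletin (6‑hydroxy‑7‑methoxy‑2H‑chromen‑2‑one)
Product: 2 6‑hydroxy‑7‑methoxy‑2‑oxo‑2H‑chromene‑5‑carbaldehyde
Conditions: MgCl2, Et3N, (CH2O)n, MeCN, reflux; then 1 M HCl
Reagents that add atoms: paraformaldehyde (formaldehyde), C=O
Why: Magnesium‑mediated ortho‑formylation (Casnati–Skattebøl) should deliver formaldehyde from the magnesium phenoxide through a six‑membered chelate to C5, the only free position ortho to the 6‑OH, a second formaldehyde oxidising the benzylic alkoxide by hydride transfer, so that C8 (ortho only to the methoxy group) is left alone.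

Step 2
Reactants: 2 6‑hydroxy‑7‑methoxy‑2‑oxo‑2H‑chromene‑5‑carbaldehyde
Product: 3 6,7‑dimethoxy‑2‑oxo‑2H‑chromene‑5‑carbaldehyde
Conditions: MeI, K2CO3, DMF, rt
Reagents that add atoms: iodomethane, CI
Why: Williamson O‑methylation of the phenol in dry DMF should leave lactone and aldehyde untouched, and it caps the 6‑oxygen before the 5‑oxygen exists, which is what tells the two apart.

Step 3
Reactants: 3 6,7‑dimethoxy‑2‑oxo‑2H‑chromene‑5‑carbaldehyde
Product: 5 5‑hydroxy‑6,7‑dimethoxycoumarin, via aryl formate 4 (not isolated)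
Conditions: mCPBA, CH2Cl2, 0 °C to rt; then Et3N (cat.), MeOH, rt
Reagents that add atoms: 3‑chloroperoxybenzoic acid, OOC(=O)c1cccc(Cl)c1
Why: In this Baeyer–Villiger (Dakin‑type) oxidation the aryl group, ortho‑methoxylated and twisted out of conjugation by its two ortho neighbours, should migrate in the Criegee adduct to give the aryl formate, which mild transesterification cleaves without opening the lactone.

Step 4
Reactants: 6 methyl vinyl ether; 7 hexacarbonylchromium Cr(CO)6
Product: 10 tetramethylammonium pentacarbonyl(2‑methoxyprop‑2‑enoyl)chromate [NMe4][(CO)5CrC(O)C(OMe)=CH2], via 1‑methoxyvinyllithium 8 (not isolated), via lithium acylchromate 9 (not isolated)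
Conditions: t‑BuLi, THF, −78 to 0 °C; then Cr(CO)6, Et2O, 0 °C to rt; then Me4NBr, H2O
Reagents that add atoms: tetramethylammonium bromide, C[N+](C)(C)C.[Br-]
Why: α‑Lithiation of the enol ether, Fischer addition of the vinyllithium to a CO ligand of Cr(CO)6 and cation metathesis should give the storable ammonium acylmetalate, as with other lithiated enol ethers.

Step 5
Reactants: 10 tetramethylammonium pentacarbonyl(2‑methoxyprop‑2‑enoyl)chromate; 5 5‑hydroxy‑6,7‑dimethoxycoumarin
Product: 12 pentacarbonyl{[(6,7‑dimethoxy‑2‑oxo‑2H‑chromen‑5‑yl)oxy](1‑methoxyvinyl)carbene}chromium (CO)5Cr=C(OAr)C(OMe)=CH2, via acetoxycarbene complex 11 (not isolated)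
Conditions: AcBr, CH2Cl2, −40 °C; then 5, −40 to 0 °C; rapid filtration through silica under Ar, used at once
Reagents that add atoms: none
Why: O‑Acylation of the acylmetalate gives a strongly electrophilic acetoxycarbene complex (no α‑hydrogen, so no collapse to an enol ester), and addition–elimination of the phenol at the planar carbene carbon should expel acetate (acyloxy‑for‑aryloxy exchange of Fischer carbene complexes), a substitution that is far less sensitive to the two ortho substituents of the 5‑OH than an arylation.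

Step 6
Reactants: 12 pentacarbonyl{[(6,7‑dimethoxy‑2‑oxo‑2H‑chromen‑5‑yl)oxy](1‑methoxyvinyl)carbene}chromium; 13 3,3‑diethoxyprop‑1‑yne
Product: 15 5‑[5‑(diethoxymethyl)‑4‑hydroxy‑2‑methoxyphenoxy]‑6,7‑dimethoxycoumarin, via tricarbonylchromium arene complex 14 (not isolated)
Conditions: 13 (2 equiv), THF (0.05 M), 50 °C, Ar; then air, rt; Et3N‑deactivated silica
Reagents that add atoms: none
Why: Loss of one CO from 12 opens a site for alkyne 13, which inserts into the Cr=C bond with its unsubstituted carbon bonding to the carbene carbon (C6–C5); CO insertion (C4a–C8a) then gives a chromium‑bound dienylketene that undergoes 6π‑electrocyclisation onto the CH2 terminus of the 1‑methoxyvinyl group (C8a–C8), and the cyclohexadienone tautomerises to the phenol, first held as the Cr(CO)3 complex 14 and freed by air. This is the Dötz benzannulation, whose closest precedents are alkenyl(aryloxy)carbene complexes of zerovalent chromium giving diaryl ethers and α‑alkoxyalkenyl carbene complexes giving alkoxy‑substituted phenols; 12 combines the two features. The benzene ring of unit Q is the only ring closed, by electrocyclic ring closure of the ketene intermediate after two intermolecular insertions. No stereocentre is formed. The step needs the diethoxymethyl‑bearing alkyne carbon next to the CO‑derived carbon, which is the normal regiochemistry of terminal alkynes because the substituted alkyne carbon stays remote from the carbene substituents during insertion, and it needs CO insertion over five‑ring formation, which chromium and an alkenyl (not aryl) carbene substituent favour. The mild temperature should keep the C3=C4 bond of unit P from being intercepted by the carbene, and air, not a strong oxidant, is used for demetalation so that the hydroquinone monoether is not oxidised to a quinone.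

Step 7
Reactants: 15 5‑[5‑(diethoxymethyl)‑4‑hydroxy‑2‑methoxyphenoxy]‑6,7‑dimethoxycoumarin
Product: 16 5‑[(6,7‑dimethoxy‑2‑oxo‑2H‑chromen‑5‑yl)oxy]‑2‑hydroxy‑4‑methoxybenzaldehyde
Conditions: TsOH·H2O (cat.), acetone/H2O, rt
Reagents that add atoms: water, O
Why: Acid‑catalysed acetal hydrolysis should proceed readily through an oxocarbenium ion stabilised by the ortho and para oxygen donors, while lactone, diaryl ether and methyl ethers are inert to dilute acid at rt.

Step 8
Reactants: 16 5‑[(6,7‑dimethoxy‑2‑oxo‑2H‑chromen‑5‑yl)oxy]‑2‑hydroxy‑4‑methoxybenzaldehyde; 17 ethyl (triphenylphosphoranylidene)acetate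
Product: 19 6‑[(6,7‑dimethoxy‑2‑oxo‑2H‑chromen‑5‑yl)oxy]‑7‑methoxycoumarin, via ethyl 2‑hydroxycinnamate 18 (not isolated)
Conditions: PhNEt2, reflux, N2
Reagents that add atoms: none
Why: Wittig olefination of the salicylaldehyde gives the cinnamate, and at the reflux temperature of N,N‑diethylaniline the E isomer should equilibrate with the Z isomer, which lactonises with loss of ethanol to close the pyranone ring of unit Q.

Step 9
Reactants: 19 6‑[(6,7‑dimethoxy‑2‑oxo‑2H‑chromen‑5‑yl)oxy]‑7‑methoxycoumarin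
Product: 20 6‑[(6,7‑dihydroxy‑2‑oxo‑2H‑chromen‑5‑yl)oxy]‑7‑hydroxycoumarin (target)
Conditions: BBr3 (excess), CH2Cl2, −78 °C to rt; then H2O
Reagents that add atoms: none
Why: In this Lewis acid O‑demethylation BBr3 coordinates each methoxy oxygen and bromide cleaves the O–CH3 bond by SN2, while the diaryl ether (no sp3 C–O bond) and both lactones should survive and hydrolysis of the aryl borates releases the three phenols.

**Compound list**

1 | isoscopoletin (6‑hydroxy‑7‑methoxy‑2H‑chromen‑2‑one) | COc1cc2oc(=O)ccc2cc1O | starting material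
2 | 6‑hydroxy‑7‑methoxy‑2‑oxo‑2H‑chromene‑5‑carbaldehyde | COc1cc2oc(=O)ccc2c(C=O)c1O | intermediate
3 | 6,7‑dimethoxy‑2‑oxo‑2H‑chromene‑5‑carbaldehyde | COc1cc2oc(=O)ccc2c(C=O)c1OC | intermediate
4 | 6,7‑dimethoxy‑2‑oxo‑2H‑chromen‑5‑yl formate (not isolated) | COc1cc2oc(=O)ccc2c(OC=O)c1OC | intermediate
5 | 5‑hydroxy‑6,7‑dimethoxy‑2H‑chromen‑2‑one | COc1cc2oc(=O)ccc2c(O)c1OC | intermediate
6 | methyl vinyl ether | COC=C | starting material
7 | hexacarbonylchromium Cr(CO)6 | O=C=[Cr](=C=O)(=C=O)(=C=O)(=C=O)=C=O | starting material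
8 | 1‑methoxyvinyllithium CH2=C(OMe)Li (not isolated) | [Li]C(=C)OC | intermediate
9 | lithium pentacarbonyl(2‑methoxyprop‑2‑enoyl)chromate Li[(CO)5CrC(O)C(OMe)=CH2] (not isolated) | [Li+].C=C(OC)C([O-])=[Cr](=C=O)(=C=O)(=C=O)(=C=O)=C=O | intermediate
10 | tetramethylammonium pentacarbonyl(2‑methoxyprop‑2‑enoyl)chromate [NMe4][(CO)5CrC(O)C(OMe)=CH2] | C[N+](C)(C)C.C=C(OC)C([O-])=[Cr](=C=O)(=C=O)(=C=O)(=C=O)=C=O | intermediate
11 | pentacarbonyl[acetoxy(1‑methoxyvinyl)carbene]chromium (CO)5Cr=C(OAc)C(OMe)=CH2 (not isolated) | C=C(OC)C(OC(C)=O)=[Cr](=C=O)(=C=O)(=C=O)(=C=O)=C=O | intermediate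
12 | pentacarbonyl{[(6,7‑dimethoxy‑2‑oxo‑2H‑chromen‑5‑yl)oxy](1‑methoxyvinyl)carbene}chromium (CO)5Cr=C(OAr)C(OMe)=CH2 | C=C(OC)C(Oc1c(OC)c(OC)cc2oc(=O)ccc12)=[Cr](=C=O)(=C=O)(=C=O)(=C=O)=C=O | intermediate
13 | 3,3‑diethoxyprop‑1‑yne | C#CC(OCC)OCC | starting material
14 | tricarbonyl(η6‑arene)chromium complex of 15, (arene)Cr(CO)3 with chromium on the new phenol ring, η6 bonding written as a dot (not isolated) | CCOC(OCC)c1cc(Oc2c(OC)c(OC)cc3oc(=O)ccc23)c(OC)cc1O.[Cr](=C=O)(=C=O)=C=O | intermediate
15 | 5‑[5‑(diethoxymethyl)‑4‑hydroxy‑2‑methoxyphenoxy]‑6,7‑dimethoxy‑2H‑chromen‑2‑one | CCOC(OCC)c1cc(Oc2c(OC)c(OC)cc3oc(=O)ccc23)c(OC)cc1O | intermediate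
16 | 5‑[(6,7‑dimethoxy‑2‑oxo‑2H‑chromen‑5‑yl)oxy]‑2‑hydroxy‑4‑methoxybenzaldehyde | O=Cc1cc(Oc2c(OC)c(OC)cc3oc(=O)ccc23)c(OC)cc1O | intermediate
17 | ethyl (triphenylphosphoranylidene)acetate | CCOC(=O)C=P(c1ccccc1)(c1ccccc1)c1ccccc1 | starting material
18 | ethyl (E)‑3‑{5‑[(6,7‑dimethoxy‑2‑oxo‑2H‑chromen‑5‑yl)oxy]‑2‑hydroxy‑4‑methoxyphenyl}prop‑2‑enoate (E isomer drawn; the Z isomer reached on heating is the one that lactonises; not isolated) | CCOC(=O)/C=C/c1cc(Oc2c(OC)c(OC)cc3oc(=O)ccc23)c(OC)cc1O | intermediate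
19 | 6‑[(6,7‑dimethoxy‑2‑oxo‑2H‑chromen‑5‑yl)oxy]‑7‑methoxy‑2H‑chromen‑2‑one | COc1cc2oc(=O)ccc2cc1Oc1c(OC)c(OC)cc2oc(=O)ccc12 | intermediate
20 | 6‑[(6,7‑dihydroxy‑2‑oxo‑2H‑chromen‑5‑yl)oxy]‑7‑hydroxy‑2H‑chromen‑2‑one | O=c1ccc2cc(Oc3c(O)c(O)cc4oc(=O)ccc34)c(O)cc2o1 | target

**Step count and risks**

Total step count: 9.
Longest linear sequence: 8 steps (1 → 2 → 3 → 5 → 12 → 15 → 16 → 19 → 20; the chromium branch 6 + 7 → 10 joins at step 5).

Steps most likely to fail:

1. Step 5. The acetoxycarbene complex may decompose, or be attacked at its acetyl carbonyl (returning the acylmetalate) or at the vinyl terminus in conjugate fashion, faster than the hindered phenol substitutes at the carbene carbon. The fallback gives up the carbene route to the ether bond; it sets out from 5 and comes back at 19. Commercial 5‑bromo‑2‑hydroxy‑4‑methoxybenzaldehyde (COc1cc(O)c(C=O)cc1Br) would be heated with ylide 17 in N,N‑diethylaniline to give 6‑bromo‑7‑methoxycoumarin F1. Phenol 5 would then be O‑arylated with F1 by Ullmann coupling (CuI, picolinic acid, K3PO4, DMSO, 90–110 °C), giving 19 directly.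

2. Step 6. Thermal decay of the aryloxycarbene complex, uptake of a second alkyne, cyclisation without CO insertion, or interception of the carbene by the C3=C4 bond of unit P may outrun the benzannulation. The fallback builds the aryl ether on a preformed benzene ring; it sets out from 5 and comes back at 16. SNAr of 5 on commercial 4‑fluoro‑3‑methoxybenzaldehyde (COc1cc(C=O)ccc1F; K2CO3, DMF, 110 °C) would give 4‑[(6,7‑dimethoxy‑2‑oxo‑2H‑chromen‑5‑yl)oxy]‑3‑methoxybenzaldehyde F2. Baeyer–Villiger oxidation (mCPBA, CH2Cl2) would give 4‑[(6,7‑dimethoxy‑2‑oxo‑2H‑chromen‑5‑yl)oxy]‑3‑methoxyphenyl formate F3, and methanolysis (Et3N, MeOH) 5‑(4‑hydroxy‑2‑methoxyphenoxy)‑6,7‑dimethoxycoumarin F4. Magnesium‑mediated ortho‑formylation of F4 (MgCl2, Et3N, (CH2O)n, MeCN, reflux), which should go to the unhindered ortho position para to the methoxy group, would give 16.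

3. Step 3. Hydride instead of aryl migration in the Criegee adduct would lead to the carboxylic acid, because the migrating ring carries an electron‑poor vinyl group next to the formyl carbon. The fallback introduces the 5‑oxygen through a halide and also bypasses steps 1 and 2; it sets out from 1 and comes back at 5. Bromination ortho to the 6‑OH (NBS, MeCN, 0 °C) would give 5‑bromo‑6‑hydroxy‑7‑methoxycoumarin F5, and methylation (MeI, K2CO3, DMF) 5‑bromo‑6,7‑dimethoxycoumarin F6. Miyaura borylation (B2pin2, PdCl2(dppf), KOAc, dioxane, 90 °C) would give 6,7‑dimethoxy‑5‑(4,4,5,5‑tetramethyl‑1,3,2‑dioxaborolan‑2‑yl)coumarin F7, which NaBO3·4H2O in THF/H2O would oxidise to 5.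

Further compounds
F1 | step 5 | 6‑bromo‑7‑methoxy‑2H‑chromen‑2‑one | COc1cc2oc(=O)ccc2cc1Br
F2 | step 6 | 4‑[(6,7‑dimethoxy‑2‑oxo‑2H‑chromen‑5‑yl)oxy]‑3‑methoxybenzaldehyde | COc1cc(C=O)ccc1Oc1c(OC)c(OC)cc2oc(=O)ccc12
F3 | step 6 | 4‑[(6,7‑dimethoxy‑2‑oxo‑2H‑chromen‑5‑yl)oxy]‑3‑methoxyphenyl formate | COc1cc(OC=O)ccc1Oc1c(OC)c(OC)cc2oc(=O)ccc12
F4 | step 6 | 5‑(4‑hydroxy‑2‑methoxyphenoxy)‑6,7‑dimethoxy‑2H‑chromen‑2‑one | COc1cc(O)ccc1Oc1c(OC)c(OC)cc2oc(=O)ccc12
F5 | step 3 | 5‑bromo‑6‑hydroxy‑7‑methoxy‑2H‑chromen‑2‑one | COc1cc2oc(=O)ccc2c(Br)c1O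
F6 | step 3 | 5‑bromo‑6,7‑dimethoxy‑2H‑chromen‑2‑one | COc1cc2oc(=O)ccc2c(Br)c1OC
F7 | step 3 | 6,7‑dimethoxy‑5‑(4,4,5,5‑tetramethyl‑1,3,2‑dioxaborolan‑2‑yl)‑2H‑chromen‑2‑one | COc1cc2oc(=O)ccc2c(B2OC(C)(C)C(C)(C)O2)c1OC
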